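## Analysis of the target

The target is a flavonol: a 4H-chromen-4-one (benzo ring A fused to pyranone ring C) carrying a 3-hydroxy-4-methoxyphenyl ring B at C2, hydroxyls at C3 and C5, a methoxy group at C7 and 3-methylbut-2-enyl (prenyl) groups at C6 and C8. It has no stereocentre and no stereogenic double bond, so configuration is not an issue. Ring A is hexasubstituted with oxygen and carbon alternating around it (C4a acyl, C5 O, C6 prenyl, C7 OMe, C8 prenyl, C8a O1), so no position is left for late corrections.

The feature the route is built on is this: C6 is ortho to the C5 oxygen and para to O1 at C8a, while C8 is ortho to O1 and para to the C5 oxygen. Once the O1–C2 bond of ring C is opened, those two oxygens are equivalent phenols flanking the C4 acyl carbon, and the C7 methoxy group lies on the mirror plane.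

The sensitive groups are the two trisubstituted alkenes and the 3-hydroxy-4-pyranone. Under acid a prenyl group adds the neighbouring 5-hydroxyl to give a chroman; the alkenes also rule out hydrogenolysis and electrophilic oxidants. The flavonol unit is sensitive to base with oxygen and chelates metals. The two methyl ethers have to be in place from the start, because late methylation among three free hydroxyls would not be selective.

The difficulty is therefore not ring C, for which a reliable oxidative closure exists, but the two aryl–prenyl bonds on a ring that ends up fully substituted.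

## Retrosynthetic reasoning

**13 to 12.** The last operation only uncovers the 5-hydroxyl and the 3'-hydroxyl. Both are carried as methoxymethyl ethers in 12. These survive the strongly alkaline steps, and the ether at O5 is unusually labile because the freed hydroxyl chelates the C4 carbonyl, so the acid exposure of the prenyl groups can be kept short.

**12 to 10.** Ring C is cut at O1–C2 and at the C3–O bond. This leads back to the 2'-hydroxychalcone 10. The forward reaction is the Algar–Flynn–Oyamada oxidation, which runs through the dihydroflavonol 11. It uses a nucleophilic oxidant, so the isolated alkenes of the prenyl groups should not be touched.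

**10 to 7 and 9.** The enone is cut at its C=C bond (C2–C3 of the later flavonol) by a Claisen–Schmidt condensation. Ring B arrives as aldehyde 9, made from isovanillin 8, so the 3'-OH/4'-OMe pattern is bought rather than made.

**7 to 6.** Ketone 6 has a mirror plane through the acetyl group and C4. Monoprotection therefore gives a single product, and the oxygen left free becomes O1 while the protected one becomes the 5-hydroxyl. The symmetry removes any question of which phenol closes ring C.

**6 to 2 (key disconnection).** Both aryl–prenyl C–C bonds are cut at once and traced back to two aryl–O–prenyl bonds in the isomeric bis(ether) 2.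
- Each prenyl carbon of 6 is para to one phenolic oxygen, so each group can be delivered by an ortho-Claisen shift followed by a Cope shift.
- The two inversions of the allyl unit cancel, so it arrives as a normal prenyl group.
- The two relays cross: the ether at O2 feeds C5 and the ether at O6 feeds C3, through intermediates 3, 4 and 5.
- The cut is made here and not at the chalcone or flavonol stage because only the open acetophenone offers both oxygens as ethers, and because a plain ketone tolerates the temperature.
- Simple primary ethers are chosen over the isomeric tertiary allyl ethers. The latter would need only one shift each, but could not be installed cleanly on two hindered, chelated phenols.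
- The gain is that a tetrasubstituted symmetric arene becomes the hexasubstituted ring A in one thermal operation, with no reagent and no regiochemical choice left open.

**2 to 1.** The two C–O bonds are made by twofold O-alkylation of commercial 1 with a simple prenyl halide. Compound 1 already carries the C7 methoxy group and the C4 carbon.

## Alternatives that were turned down

**Alternative 1:** The textbook route. The disconnection is the same endgame (chalcone, then oxidative closure of ring C), with the two aryl–prenyl bonds made by direct electrophilic C-alkylation. The forward key step treats the parent trihydroxyacetophenone with a prenyl halide in aqueous alkali to give triol A1, which is then methylated at the central hydroxyl. It was turned down for these reasons: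
- The phenoxide is ambident at three oxygens and two carbons. O-alkylation, mono- and over-alkylation and geminal dialkylation with loss of aromaticity all compete, and nothing in the substrate directs the outcome.
- The later methylation has to pick the one hydroxyl that sits between two prenyl groups.
- The step count is no lower, and the material balance rests on separating a statistical mixture.

**Alternative 2:** De novo construction of ring A by a benzannulation of the Danheiser type. The disconnection cuts C5–C6, C7–C8 and C4a–C5. In the forward step a photochemical Wolff rearrangement of diazo ketone A2 gives a vinylketene. This adds to ynol ether A3 in a [2+2] fashion, the cyclobutenone opens, and a six-electron electrocyclization onto the pyranone C=C followed by tautomerization gives flavonol ether A4 with every substituent of ring A placed by the mechanism. It is the most elegant answer to the substitution pattern, but it was turned down: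
- A2 needs a fully substituted 2-aryl-3-alkoxy-4-pyranone carrying a homologated acyl side chain, roughly eight steps before the key step.
- The diazo carbon carries a CH2 group, so a 1,2-hydrogen shift to an enone competes with the Wolff shift.
- The pyranone is itself photoactive, and A3 is a volatile, hydrolytically labile reagent.
- The route would spend more steps on building the benzene ring than the whole of the chosen route, when that ring can be bought with three of its six substituents in place.

**Alternative 3:** Late-stage twofold cross-coupling. The disconnection cuts the same two aryl–prenyl bonds, but on the finished flavonol. The forward sequence makes the unprenylated flavonol A5, iodinates it to the 6,8-diiodide A6, and couples twice with a prenylstannane or prenylboronate under zerovalent palladium. It was turned down: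
- A5 already costs the full chalcone and oxidation sequence.
- Iodination has to discriminate ring A from the phenolic ring B, whose positions ortho and para to the 3'-hydroxyl are activated. This forces extra protection.
- Each C–I bond is flanked by two ortho substituents, so oxidative addition and transmetalation are slow and reductive loss of iodine competes.
- Allyl-metal reagents can transfer through either terminus, which would put 1,1-dimethylallyl isomers into a product that cannot be purified by symmetry.
- The route is longer and leaves its risk at the last C–C bond-forming step.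

Key step: step 2

## Route

Assumption: compounds 1 and 8 are taken as commercial. The target is achiral; the E geometry of 10 and the transient sp3 centres of 3, 5 and 11 are all erased on the way to 13.

Step 1
Reactants: 1 1-(2,6-dihydroxy-4-methoxyphenyl)ethanone
Product: 2 1-[4-methoxy-2,6-bis(3-methylbut-2-enyloxy)phenyl]ethanone
Conditions: prenyl bromide (2.6 equiv), K2CO3, DMF, 60 °C
Reagents that add atoms: prenyl bromide (1-bromo-3-methylbut-2-ene), CC(C)=CCBr
Why: Williamson etherification of both phenols; carbonate in a dipolar aprotic solvent should favour O- over C-alkylation, and the second, chelated hydroxyl is driven to react by the excess halide and gentle heating.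

Step 2
Reactants: 2 1-[4-methoxy-2,6-bis(3-methylbut-2-enyloxy)phenyl]ethanone
Product: 6 1-[2,6-dihydroxy-4-methoxy-3,5-bis(3-methylbut-2-enyl)phenyl]ethanone, via ortho-dienone 3 (not isolated), via mono-rearranged phenol 4 (not isolated), via gem-diallyl dienone 5 (not isolated)
Conditions: PhNEt2, 200 °C, sealed tube, argon
Reagents that add atoms: none
Why: Each aryl prenyl ether undergoes an ortho-Claisen [3,3] shift to a cyclohexa-2,4-dienone bearing a 2-methylbut-3-en-2-yl group (3 from the first ether), and a Cope [3,3] shift then carries that group, inverted a second time and hence as a normal 3-methylbut-2-enyl unit, to the carbon para to the oxygen, where tautomerization gives phenol 4. The second ether repeats the sequence in the opposite direction through dienone 5, so the two relays cross and end at C5 and C3 of the acetophenone ring. The closest known reaction type is the thermal para-Claisen–Cope rearrangement of 2-acylaryl prenyl ethers of the phloroglucinol series in N,N-dialkylanilines, here run twice in one flask. No ring is closed and no stereocentre survives, since the sp3 carbons of 3 and 5 are transient and are erased on rearomatization. Regiochemistry is secured by the substrate, because the acetyl-bearing and methoxy-bearing carbons cannot rearomatize and C3 and C5 are the only termini at which a hydrogen can be lost. The step needs the Cope shift of 3 to outrun enolization, which would freeze a reverse prenyl group at the ortho carbon; the high temperature and the compression of the tertiary group between the carbonyl and the methoxy-bearing carbon favour the shift, and the amine solvent buffers adventitious acid that would close chromans. In dienone 5 no enolization is possible, and the tertiary allyl unit should migrate in preference to the primary one because its shift breaks the more congested bond and forms the new bond at an unsubstituted allyl terminus. The two phenols set free are exactly those needed later, one for ring C and one as the 5-hydroxyl.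

Step 3
Reactants: 6 1-[2,6-dihydroxy-4-methoxy-3,5-bis(3-methylbut-2-enyl)phenyl]ethanone
Product: 7 1-[2-hydroxy-4-methoxy-6-(methoxymethoxy)-3,5-bis(3-methylbut-2-enyl)phenyl]ethanone
Conditions: MOMCl (1.1 equiv), iPr2NEt, CH2Cl2, 0 °C to rt
Reagents that add atoms: chloromethyl methyl ether (MOMCl), COCCl
Why: O-Methoxymethylation; the two hydroxyls of 6 are equivalent, and after the first alkylation the remaining one is locked in a hydrogen bond to the carbonyl and shielded by a prenyl group, so a second alkylation should be much slower.

Step 4
Reactants: 8 3-hydroxy-4-methoxybenzaldehyde (isovanillin)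
Product: 9 4-methoxy-3-(methoxymethoxy)benzaldehyde
Conditions: MOMCl, iPr2NEt, CH2Cl2, 0 °C to rt
Reagents that add atoms: chloromethyl methyl ether (MOMCl), COCCl
Why: O-Methoxymethylation of the only phenol; the ether is stable to the alkaline steps 5 and 6 and leaves together with the ring A ether in step 7.

Step 5
Reactants: 7 1-[2-hydroxy-4-methoxy-6-(methoxymethoxy)-3,5-bis(3-methylbut-2-enyl)phenyl]ethanone; 9 4-methoxy-3-(methoxymethoxy)benzaldehyde
Product: 10 (E)-1-[2-hydroxy-4-methoxy-6-(methoxymethoxy)-3,5-bis(3-methylbut-2-enyl)phenyl]-3-[4-methoxy-3-(methoxymethoxy)phenyl]prop-2-en-1-one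
Conditions: KOH (50% aq.), EtOH, rt
Reagents that add atoms: none
Why: Claisen–Schmidt condensation; 9 cannot enolize, the methyl ketone is the only enolizable partner, and E1cB dehydration of the aldol gives the conjugated E enone, which is isolated as the chelated phenol after acidification.

Step 6
Reactants: 10 (E)-1-[2-hydroxy-4-methoxy-6-(methoxymethoxy)-3,5-bis(3-methylbut-2-enyl)phenyl]-3-[4-methoxy-3-(methoxymethoxy)phenyl]prop-2-en-1-one
Product: 12 3-hydroxy-7-methoxy-5-(methoxymethoxy)-2-[4-methoxy-3-(methoxymethoxy)phenyl]-6,8-bis(3-methylbut-2-enyl)-4H-chromen-4-one, via trans-dihydroflavonol 11 (not isolated)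
Conditions: 30% H2O2, aq. NaOH, MeOH/THF, 0 °C to rt
Reagents that add atoms: hydrogen peroxide, OO
Why: Algar–Flynn–Oyamada oxidation; hydroperoxide attacks the enone, the 2'-phenoxide closes ring C at the benzylic carbon to give 11, and further oxidation of its enolate gives the flavonol, while the nucleophilic oxidant should leave the isolated trisubstituted alkenes untouched and the two stereocentres of 11 are destroyed.

Step 7
Reactants: 12 3-hydroxy-7-methoxy-5-(methoxymethoxy)-2-[4-methoxy-3-(methoxymethoxy)phenyl]-6,8-bis(3-methylbut-2-enyl)-4H-chromen-4-one
Product: 13 3,5-dihydroxy-2-(3-hydroxy-4-methoxyphenyl)-7-methoxy-6,8-bis(3-methylbut-2-enyl)-4H-chromen-4-one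
Conditions: 3 M HCl (aq.), MeOH, 45 °C
Reagents that add atoms: none
Why: Acid-catalysed acetal exchange with methanol removes both methoxymethyl groups; the ether at O5 goes first because the freed hydroxyl chelates the C4 carbonyl, and the mild temperature and short exposure are meant to spare the prenyl groups from addition of the neighbouring hydroxyl.

## Compound list

1 | 1-(2,6-dihydroxy-4-methoxyphenyl)ethanone | CC(=O)c1c(O)cc(OC)cc1O | starting material
2 | 1-[4-methoxy-2,6-bis(3-methylbut-2-enyloxy)phenyl]ethanone | CC(=O)c1c(OCC=C(C)C)cc(OC)cc1OCC=C(C)C | intermediate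
3 | 2-acetyl-5-methoxy-6-(2-methylbut-3-en-2-yl)-3-(3-methylbut-2-enyloxy)cyclohexa-2,4-dien-1-one (racemic, transient) | CC(=O)C1=C(OCC=C(C)C)C=C(OC)C(C(C)(C)C=C)C1=O | intermediate (not isolated)
4 | 1-[6-hydroxy-4-methoxy-3-(3-methylbut-2-enyl)-2-(3-methylbut-2-enyloxy)phenyl]ethanone | CC(=O)c1c(O)cc(OC)c(CC=C(C)C)c1OCC=C(C)C | intermediate (not isolated)
5 | 2-acetyl-3-hydroxy-5-methoxy-6-(2-methylbut-3-en-2-yl)-6-(3-methylbut-2-enyl)cyclohexa-2,4-dien-1-one (racemic, transient) | CC(=O)C1=C(O)C=C(OC)C(CC=C(C)C)(C(C)(C)C=C)C1=O | intermediate (not isolated)
6 | 1-[2,6-dihydroxy-4-methoxy-3,5-bis(3-methylbut-2-enyl)phenyl]ethanone | CC(=O)c1c(O)c(CC=C(C)C)c(OC)c(CC=C(C)C)c1O | intermediate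
7 | 1-[2-hydroxy-4-methoxy-6-(methoxymethoxy)-3,5-bis(3-methylbut-2-enyl)phenyl]ethanone | CC(=O)c1c(O)c(CC=C(C)C)c(OC)c(CC=C(C)C)c1OCOC | intermediate
8 | 3-hydroxy-4-methoxybenzaldehyde (isovanillin) | COc1ccc(C=O)cc1O | starting material
9 | 4-methoxy-3-(methoxymethoxy)benzaldehyde | COCOc1cc(C=O)ccc1OC | intermediate
10 | (E)-1-[2-hydroxy-4-methoxy-6-(methoxymethoxy)-3,5-bis(3-methylbut-2-enyl)phenyl]-3-[4-methoxy-3-(methoxymethoxy)phenyl]prop-2-en-1-one | COCOc1cc(/C=C/C(=O)c2c(O)c(CC=C(C)C)c(OC)c(CC=C(C)C)c2OCOC)ccc1OC | intermediate
11 | trans-3-hydroxy-7-methoxy-5-(methoxymethoxy)-2-[4-methoxy-3-(methoxymethoxy)phenyl]-6,8-bis(3-methylbut-2-enyl)-2,3-dihydro-4H-chromen-4-one (racemic; 2R,3R enantiomer drawn) | COCOc1cc([C@H]2Oc3c(CC=C(C)C)c(OC)c(CC=C(C)C)c(OCOC)c3C(=O)[C@@H]2O)ccc1OC | intermediate (not isolated)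
12 | 3-hydroxy-7-methoxy-5-(methoxymethoxy)-2-[4-methoxy-3-(methoxymethoxy)phenyl]-6,8-bis(3-methylbut-2-enyl)-4H-chromen-4-one | COCOc1cc(-c2oc3c(CC=C(C)C)c(OC)c(CC=C(C)C)c(OCOC)c3c(=O)c2O)ccc1OC | intermediate
13 | 3,5-dihydroxy-2-(3-hydroxy-4-methoxyphenyl)-7-methoxy-6,8-bis(3-methylbut-2-enyl)-4H-chromen-4-one | COc1ccc(-c2oc3c(CC=C(C)C)c(OC)c(CC=C(C)C)c(O)c3c(=O)c2O)cc1O | target

## Step count and risk

Total step count: 7. Longest linear sequence: 6 (steps 1, 2, 3, 5, 6, 7).

**Step 2 (key step).** Three things are most likely to go wrong:
- Enolization of the first ortho-dienone 3 before its Cope shift, which would fix a 1,1-dimethylallyl group next to the oxygen.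
- Thermal loss of a prenyl group, or closure of an ortho-prenylphenol to a chroman at 200 °C.
- Migration of the primary instead of the tertiary allyl unit from dienone 5.

Each of these lowers the yield of an isomer family that is hard to separate. The fallback builds the prenyl alkenes by metathesis instead of carrying them through the rearrangement. It sets out from 1 and comes back at 6.
- Twofold O-allylation of 1 (allyl bromide, K2CO3, DMF) should give 1-[4-methoxy-2,6-bis(prop-2-enyloxy)phenyl]ethanone F1.
- A twofold ortho-Claisen rearrangement in PhNEt2 at 200 °C should give 1-[2,6-dihydroxy-4-methoxy-3,5-bis(prop-2-enyl)phenyl]ethanone F2. An unsubstituted allyl group gives the same product from either terminus, and the only open ortho positions are C3 and C5.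
- Twofold cross-metathesis of F2 with 2-methylbut-2-ene, using the second-generation Grubbs catalyst RuCl2(=CHPh)(H2IMes)(PCy3) in CH2Cl2 at 40 °C, should return to 6.

**Step 6.** The 6'-substituent twists the aroyl group, which can divert ring closure to the α-carbon (five-membered ring, aurone pathway). Peroxide addition to this electron-rich enone may be slow, and oxidation of 11 may stop short. The fallback separates epoxidation from ring closure. It sets out from 10 and comes back at 13.
- Methoxymethylation of the 2'-hydroxyl (NaH, MOMCl, DMF) should give (E)-1-[4-methoxy-2,6-bis(methoxymethoxy)-3,5-bis(3-methylbut-2-enyl)phenyl]-3-[4-methoxy-3-(methoxymethoxy)phenyl]prop-2-en-1-one F3.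
- Alkaline hydrogen peroxide should give the racemic trans-epoxy ketone [4-methoxy-2,6-bis(methoxymethoxy)-3,5-bis(3-methylbut-2-enyl)phenyl]{3-[4-methoxy-3-(methoxymethoxy)phenyl]oxiran-2-yl}methanone F4.
- Methanolic HCl at 45 °C should remove the three acetal groups and let the freed phenol open the epoxide at the benzylic carbon, giving racemic trans-3,5-dihydroxy-2-(3-hydroxy-4-methoxyphenyl)-7-methoxy-6,8-bis(3-methylbut-2-enyl)-2,3-dihydro-4H-chromen-4-one F5.
- Aerobic dehydrogenation of F5 under mild base (O2, K2CO3, MeOH, rt) should give 13.

**Step 7.** Protonation of a prenyl double bond and capture by the adjacent 5-hydroxyl (chroman formation), or hydration of the alkene, may compete with cleavage of the slower ring B acetal. The fallback replaces acid-labile protection with allyl ethers that are removed under neutral conditions. It sets out from 6 and 8 and comes back at 13.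
- Monoallylation of 6 (allyl bromide, K2CO3, acetone) should give 1-[2-hydroxy-4-methoxy-3,5-bis(3-methylbut-2-enyl)-6-(prop-2-enyloxy)phenyl]ethanone F6.
- Allylation of 8 should give 4-methoxy-3-(prop-2-enyloxy)benzaldehyde F7.
- Claisen–Schmidt condensation of F6 with F7 should give (E)-1-[2-hydroxy-4-methoxy-3,5-bis(3-methylbut-2-enyl)-6-(prop-2-enyloxy)phenyl]-3-[4-methoxy-3-(prop-2-enyloxy)phenyl]prop-2-en-1-one F8.
- Algar–Flynn–Oyamada oxidation should give 3-hydroxy-7-methoxy-2-[4-methoxy-3-(prop-2-enyloxy)phenyl]-6,8-bis(3-methylbut-2-enyl)-5-(prop-2-enyloxy)-4H-chromen-4-one F9.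
- Deallylation with Pd(PPh3)4 (zerovalent palladium) and morpholine in THF at rt should give 13. The C-bound prenyl groups cannot ionize under these conditions.

**Step 1.** C-Alkylation of the ambident phenoxide at C3 or C5 and incomplete etherification of the second, chelated hydroxyl may compete. The fallback sets out from 1 and comes back at 2: a twofold Mitsunobu etherification of 1 with 3-methylbut-2-en-1-ol (PPh3, diisopropyl azodicarboxylate, THF). This activates the alcohol rather than the phenoxide, so no carbon nucleophile is generated. It makes no new compound (F0).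

## Further compounds

F1 | step 2 | 1-[4-methoxy-2,6-bis(prop-2-enyloxy)phenyl]ethanone | CC(=O)c1c(OCC=C)cc(OC)cc1OCC=C
F2 | step 2 | 1-[2,6-dihydroxy-4-methoxy-3,5-bis(prop-2-enyl)phenyl]ethanone | CC(=O)c1c(O)c(CC=C)c(OC)c(CC=C)c1O
F3 | step 6 | (E)-1-[4-methoxy-2,6-bis(methoxymethoxy)-3,5-bis(3-methylbut-2-enyl)phenyl]-3-[4-methoxy-3-(methoxymethoxy)phenyl]prop-2-en-1-one | COCOc1cc(/C=C/C(=O)c2c(OCOC)c(CC=C(C)C)c(OC)c(CC=C(C)C)c2OCOC)ccc1OC
F4 | step 6 | trans-[4-methoxy-2,6-bis(methoxymethoxy)-3,5-bis(3-methylbut-2-enyl)phenyl]{3-[4-methoxy-3-(methoxymethoxy)phenyl]oxiran-2-yl}methanone (racemic; one enantiomer drawn) | COCOc1cc([C@H]2O[C@@H]2C(=O)c2c(OCOC)c(CC=C(C)C)c(OC)c(CC=C(C)C)c2OCOC)ccc1OC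
F5 | step 6 | trans-3,5-dihydroxy-2-(3-hydroxy-4-methoxyphenyl)-7-methoxy-6,8-bis(3-methylbut-2-enyl)-2,3-dihydro-4H-chromen-4-one (racemic; 2R,3R enantiomer drawn) | COc1ccc([C@H]2Oc3c(CC=C(C)C)c(OC)c(CC=C(C)C)c(O)c3C(=O)[C@@H]2O)cc1O
F6 | step 7 | 1-[2-hydroxy-4-methoxy-3,5-bis(3-methylbut-2-enyl)-6-(prop-2-enyloxy)phenyl]ethanone | CC(=O)c1c(O)c(CC=C(C)C)c(OC)c(CC=C(C)C)c1OCC=C
F7 | step 7 | 4-methoxy-3-(prop-2-enyloxy)benzaldehyde | C=CCOc1cc(C=O)ccc1OC
F8 | step 7 | (E)-1-[2-hydroxy-4-methoxy-3,5-bis(3-methylbut-2-enyl)-6-(prop-2-enyloxy)phenyl]-3-[4-methoxy-3-(prop-2-enyloxy)phenyl]prop-2-en-1-one | C=CCOc1cc(/C=C/C(=O)c2c(O)c(CC=C(C)C)c(OC)c(CC=C(C)C)c2OCC=C)ccc1OC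
F9 | step 7 | 3-hydroxy-7-methoxy-2-[4-methoxy-3-(prop-2-enyloxy)phenyl]-6,8-bis(3-methylbut-2-enyl)-5-(prop-2-enyloxy)-4H-chromen-4-one | C=CCOc1cc(-c2oc3c(CC=C(C)C)c(OC)c(CC=C(C)C)c(OCC=C)c3c(=O)c2O)ccc1OC
F0 | step 1 | none | none
A1 | alternative 1 | 1-[2,4,6-trihydroxy-3,5-bis(3-methylbut-2-enyl)phenyl]ethanone | CC(=O)c1c(O)c(CC=C(C)C)c(O)c(CC=C(C)C)c1O
A2 | alternative 2 | 2-(2-diazo-5-methylhex-4-enoyl)-5-(methoxymethoxy)-6-[4-methoxy-3-(methoxymethoxy)phenyl]-4H-pyran-4-one | CC(C)=CCC(=[N+]=[N-])C(=O)c1cc(=O)c(OCOC)c(-c2ccc(OC)c(OCOC)c2)o1
A3 | alternative 2 | 1-methoxy-5-methylhex-4-en-1-yne | COC#CCC=C(C)C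
A4 | alternative 2 | 5-hydroxy-7-methoxy-3-(methoxymethoxy)-2-[4-methoxy-3-(methoxymethoxy)phenyl]-6,8-bis(3-methylbut-2-enyl)-4H-chromen-4-one | COCOc1cc(-c2oc3c(CC=C(C)C)c(OC)c(CC=C(C)C)c(O)c3c(=O)c2OCOC)ccc1OC
A5 | alternative 3 | 3,5-dihydroxy-2-(3-hydroxy-4-methoxyphenyl)-7-methoxy-4H-chromen-4-one | COc1ccc(-c2oc3cc(OC)cc(O)c3c(=O)c2O)cc1O
A6 | alternative 3 | 3,5-dihydroxy-2-(3-hydroxy-4-methoxyphenyl)-6,8-diiodo-7-methoxy-4H-chromen-4-one | COc1ccc(-c2oc3c(I)c(OC)c(I)c(O)c3c(=O)c2O)cc1O
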